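**Retrosynthetic overview**

1. Plicatic acid 23 comes from 22 by acid removal of the tert-butyl ester, acetonide and MOM group. The ring C1–C2–C3–C4–C4a–C8a of 22 is not closed as such: it comes from the cyclopentane C4a–C1–C2–C3–C4 of spirodienone 21 by a dienone–phenol 1,2-shift of C1 from C4a to C8a (5 → 6).
2. 21 comes from quinone methide 20: the ring-A phenoxide adds through C4a to C1 (dearomative 5-exo-trig spirocyclisation). The C1–C4a bond is absent from the target; it serves to set C1 and to stage the ring expansion.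
3. Enabling feature: ring A has its free OH at C7, para to C4a, so C4a is the nucleophilic ipso carbon and a cyclohexadienone can form. Its OMe at C6 leaves C8a as the only electron-poor β-carbon of that dienone. The pendant ring has its OH at C4', para to C1, so C1 can become a quinone methide carbon.
4. 20 comes from 18 (acetonide, Ag2O), and 18 from oxolane diol 17. The trans C2/C3 diol of the tetralin is a cis diol on a temporary oxolane whose ring O joins C1 to the CH2 on C3. It is set by syn-dihydroxylation of 2,5-dihydrofuran 16 anti to the C1 aryl; hydrogenolysis of the benzylic C1–O bond then deletes that ring.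
5. 16 comes from enol triflate 10 and benzylzinc 15 (Negishi); 10 from oxolanone 9 (O–H insertion, Dieckmann); 9 from (R)-hydroxy ester 6 (asymmetric transfer hydrogenation, the only source of absolute configuration). Ring order: oxolane, then spirocyclopentane, then the tetralin ring.

Key step: step 17

Remark: atoms keep the tetralin numbering of the target in all intermediates (C1 bears the pendant aryl, C2 the carboxyl, C3 the CH2OH, C4 is the CH2, C4a/C8a are the fusion carbons of ring A, primes denote the pendant aryl); methyl 3,4-dihydroxy-5-methoxybenzoate is taken as commercially available.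

**Route**

Step 1
Reactants: 1 methyl 3,4-dihydroxy-5-methoxybenzoate
Product: 2 methyl 4-(benzyloxy)-3-hydroxy-5-methoxybenzoate
Conditions: BnBr (1.05 equiv), KHCO3, DMF, 40 °C
Reagents that add atoms: benzyl bromide, BrCc1ccccc1
Why: Williamson etherification in which the weak base should ionise only the 4-OH, which is para to the ester and the most acidic phenol.

Step 2
Reactants: 2 methyl 4-(benzyloxy)-3-hydroxy-5-methoxybenzoate
Product: 3 methyl 4-(benzyloxy)-3-methoxy-5-(methoxymethoxy)benzoate
Conditions: MOMCl, i-Pr2NEt, CH2Cl2, 0 °C → rt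
Reagents that add atoms: chloromethyl methyl ether, COCCl
Why: MOM acetal formation on the remaining phenol gives a group that should survive base, hydrogenolysis, Ag2O and fluoride and leave with acid at the end.

Step 3
Reactants: 3 methyl 4-(benzyloxy)-3-methoxy-5-(methoxymethoxy)benzoate; 4 tert-butyl acetate
Product: 5 tert-butyl 3-[4-(benzyloxy)-3-methoxy-5-(methoxymethoxy)phenyl]-3-oxopropanoate
Conditions: LiHMDS (3.3 equiv), 4 (1.6 equiv), THF, −78 → 0 °C; aq NH4Cl
Reagents that add atoms: none
Why: Crossed Claisen condensation of the lithium enolate of tert-butyl acetate with the non-enolisable aryl ester, driven by deprotonation of the β-keto ester formed.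

Step 4
Reactants: 5 tert-butyl 3-[4-(benzyloxy)-3-methoxy-5-(methoxymethoxy)phenyl]-3-oxopropanoate
Product: 6 tert-butyl (3R)-3-[4-(benzyloxy)-3-methoxy-5-(methoxymethoxy)phenyl]-3-hydroxypropanoate
Conditions: RuCl(p-cymene)[(R,R)-TsDPEN] (1 mol %), HCO2H/Et3N (5:2), EtOAc, 30 °C
Reagents that add atoms: none
Why: Noyori–Ikariya asymmetric transfer hydrogenation of an aryl ketone, in which the (R,R)-catalyst is expected by the aryl CH–π model to give the (R)-carbinol; this catalyst-controlled centre is the only source of absolute configuration.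

Step 5
Reactants: 6 tert-butyl (3R)-3-[4-(benzyloxy)-3-methoxy-5-(methoxymethoxy)phenyl]-3-hydroxypropanoate; 7 ethyl diazoacetate
Product: 8 tert-butyl (3R)-3-[4-(benzyloxy)-3-methoxy-5-(methoxymethoxy)phenyl]-3-(2-ethoxy-2-oxoethoxy)propanoate
Conditions: Rh2(OAc)4 (1 mol %), CH2Cl2, rt, slow addition of 7 (1.5 equiv)
Reagents that add atoms: none
Why: Rh(II)-carbenoid O–H insertion forms the ether under neutral conditions, so neither retro-aldol cleavage nor loss of configuration at the carbinol carbon is expected.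

Step 6
Reactants: 8 tert-butyl (3R)-3-[4-(benzyloxy)-3-methoxy-5-(methoxymethoxy)phenyl]-3-(2-ethoxy-2-oxoethoxy)propanoate
Product: 9 tert-butyl (2R)-2-[4-(benzyloxy)-3-methoxy-5-(methoxymethoxy)phenyl]-4-oxooxolane-3-carboxylate (C3 epimers and enol)
Conditions: LiHMDS (2.2 equiv), THF, −78 → −30 °C; AcOH
Reagents that add atoms: none
Why: Dieckmann condensation in which only the ethyl ester is a competent acyl acceptor, so the 4-oxooxolane-3-carboxylate should be the regioisomer formed; the new C3 centre is left undefined because it is enolised in the next step.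

Step 7
Reactants: 9 tert-butyl (2R)-2-[4-(benzyloxy)-3-methoxy-5-(methoxymethoxy)phenyl]-4-oxooxolane-3-carboxylate
Product: 10 tert-butyl (2S)-2-[4-(benzyloxy)-3-methoxy-5-(methoxymethoxy)phenyl]-4-(trifluoromethanesulfonyloxy)-2,5-dihydrofuran-3-carboxylate
Conditions: Tf2O (1.2 equiv), i-Pr2NEt, CH2Cl2, −78 °C
Reagents that add atoms: trifluoromethanesulfonic anhydride, O=S(=O)(OS(=O)(=O)C(F)(F)F)C(F)(F)F
Why: O-sulfonylation of the β-keto ester enol gives the conjugated vinyl triflate, and the low temperature with an amine base should avoid retro-oxa-Michael opening at the benzylic ether carbon (the descriptor changes from R to S only through CIP priorities).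

Step 8
Reactants: 11 vanillin
Product: 12 3-methoxy-4-(triisopropylsilyloxy)benzaldehyde
Conditions: TIPSCl, imidazole, DMF, rt
Reagents that add atoms: chlorotriisopropylsilane, CC(C)[Si](Cl)(C(C)C)C(C)C
Why: Phenol silylation; the TIPS ether should survive organozinc formation, Pd coupling, osmylation, hydrogenolysis and Ag2O and is the fluoride-labile trigger of the key step.

Step 9
Reactants: 12 3-methoxy-4-(triisopropylsilyloxy)benzaldehyde
Product: 13 [3-methoxy-4-(triisopropylsilyloxy)phenyl]methanol
Conditions: NaBH4, MeOH, 0 °C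
Reagents that add atoms: none
Why: Borohydride reduction of an aryl aldehyde, with no other reducible group present.

Step 10
Reactants: 13 [3-methoxy-4-(triisopropylsilyloxy)phenyl]methanol
Product: 14 4-(chloromethyl)-2-methoxy-1-(triisopropylsilyloxy)benzene
Conditions: SOCl2, Et3N, CH2Cl2, 0 °C; used crude
Reagents that add atoms: thionyl chloride, O=S(Cl)Cl
Why: Chlorodehydroxylation of an electron-rich benzylic alcohol through its chlorosulfite, with base present to protect the silyl ether from HCl.

Step 11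
Reactants: 14 4-(chloromethyl)-2-methoxy-1-(triisopropylsilyloxy)benzene
Product: 15 [3-methoxy-4-(triisopropylsilyloxy)benzyl]zinc chloride (THF solution, used directly)
Conditions: Zn dust (activated with TMSCl and 1,2-dibromoethane), LiCl, THF, rt
Reagents that add atoms: zinc, [Zn]
Why: LiCl-promoted oxidative insertion of zinc into a benzylic C–Cl bond gives a benzylzinc halide that tolerates the aryl silyl ether.

Step 12
Reactants: 10 tert-butyl (2S)-2-[4-(benzyloxy)-3-methoxy-5-(methoxymethoxy)phenyl]-4-(trifluoromethanesulfonyloxy)-2,5-dihydrofuran-3-carboxylate; 15 [3-methoxy-4-(triisopropylsilyloxy)benzyl]zinc chloride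
Product: 16 tert-butyl (2S)-2-[4-(benzyloxy)-3-methoxy-5-(methoxymethoxy)phenyl]-4-{[3-methoxy-4-(triisopropylsilyloxy)phenyl]methyl}-2,5-dihydrofuran-3-carboxylate
Conditions: Pd(PPh3)4 (5 mol %), THF, rt → 45 °C
Reagents that add atoms: none
Why: Negishi coupling of an electron-poor vinyl triflate with a benzylzinc halide runs under neutral conditions that should leave the esters, the silyl ether and the allylic benzylic stereocentre untouched.

Step 13
Reactants: 16 tert-butyl (2S)-2-[4-(benzyloxy)-3-methoxy-5-(methoxymethoxy)phenyl]-4-{[3-methoxy-4-(triisopropylsilyloxy)phenyl]methyl}-2,5-dihydrofuran-3-carboxylate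
Product: 17 tert-butyl (2S,3S,4R)-2-[4-(benzyloxy)-3-methoxy-5-(methoxymethoxy)phenyl]-3,4-dihydroxy-4-{[3-methoxy-4-(triisopropylsilyloxy)phenyl]methyl}oxolane-3-carboxylate
Conditions: K2OsO2(OH)4 (5 mol %), NMO (2 equiv), citric acid (1 equiv), t-BuOH/H2O (1:1), rt → 40 °C
Reagents that add atoms: N-methylmorpholine N-oxide, C[N+]1([O-])CCOCC1; water, O
Why: Catalytic osmylation (Upjohn type, acidified for an electron-poor alkene) adds both oxygens syn to the dihydrofuran face anti to the C1 aryl, so C2 and C3 are set together, cis on the oxolane (trans in the later tetralin), with the absolute sense relayed from C1.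

Step 14
Reactants: 17 tert-butyl (2S,3S,4R)-2-[4-(benzyloxy)-3-methoxy-5-(methoxymethoxy)phenyl]-3,4-dihydroxy-4-{[3-methoxy-4-(triisopropylsilyloxy)phenyl]methyl}oxolane-3-carboxylate
Product: 18 tert-butyl (2S,3R)-2,3-dihydroxy-3-(hydroxymethyl)-2-{[4-hydroxy-3-methoxy-5-(methoxymethoxy)phenyl]methyl}-4-[3-methoxy-4-(triisopropylsilyloxy)phenyl]butanoate
Conditions: H2 (3 atm), 20 % Pd(OH)2/C, EtOH/EtOAc, AcOH (cat.), rt
Reagents that add atoms: none
Why: Catalytic hydrogenolysis cleaves the aryl benzyl ether and the benzylic C1–O bond of the 2-aryloxolane (the known reductive opening of 2-aryl tetrahydrofuran lignans), which erases the relay centre at C1 and frees the 4'-OH and the CH2OH on C3, while the hindered tert-butyl ester should resist lactonisation.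

Step 15
Reactants: 18 tert-butyl (2S,3R)-2,3-dihydroxy-3-(hydroxymethyl)-2-{[4-hydroxy-3-methoxy-5-(methoxymethoxy)phenyl]methyl}-4-[3-methoxy-4-(triisopropylsilyloxy)phenyl]butanoate
Product: 19 tert-butyl (2S)-2-hydroxy-3-[4-hydroxy-3-methoxy-5-(methoxymethoxy)phenyl]-2-[(4R)-4-{[3-methoxy-4-(triisopropylsilyloxy)phenyl]methyl}-2,2-dimethyl-1,3-dioxolan-4-yl]propanoate
Conditions: 2,2-dimethoxypropane, PPTS (cat.), CH2Cl2, rt
Reagents that add atoms: 2,2-dimethoxypropane, COC(C)(C)OC
Why: Acid-catalysed transketalisation should engage the primary OH and close on the adjacent C3–OH as the five-membered terminal acetonide, which keeps the CH2OH from adding to the quinone methide later.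

Step 16
Reactants: 19 tert-butyl (2S)-2-hydroxy-3-[4-hydroxy-3-methoxy-5-(methoxymethoxy)phenyl]-2-[(4R)-4-{[3-methoxy-4-(triisopropylsilyloxy)phenyl]methyl}-2,2-dimethyl-1,3-dioxolan-4-yl]propanoate
Product: 20 tert-butyl (2S)-2-hydroxy-2-[(4R)-4-{[3-methoxy-4-(triisopropylsilyloxy)phenyl]methyl}-2,2-dimethyl-1,3-dioxolan-4-yl]-3-[3-methoxy-5-(methoxymethoxy)-4-oxocyclohexa-2,5-dien-1-ylidene]propanoate (p-quinone methide at C1, E/Z mixture)
Conditions: Ag2O (5 equiv), CH2Cl2, rt, dark; filtration, used directly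
Reagents that add atoms: none
Why: Ag2O dehydrogenation of a 4-alkyl-2,6-dialkoxyphenol gives the p-quinone methide, which cannot tautomerise to a styrene because C2 is quaternary.

Step 17
Reactants: 20 tert-butyl (2S)-2-hydroxy-2-[(4R)-4-{[3-methoxy-4-(triisopropylsilyloxy)phenyl]methyl}-2,2-dimethyl-1,3-dioxolan-4-yl]-3-[3-methoxy-5-(methoxymethoxy)-4-oxocyclohexa-2,5-dien-1-ylidene]propanoate
Product: 22 tert-butyl plicatate 3-O/CH2O-acetonide 3'-O-MOM ether, via spirodienone 21 (not isolated)
Conditions: TBAF (1.1 equiv), THF (0.01 M), −40 → 0 °C; then CF3CO2H (5 equiv), CH2Cl2, −20 → 0 °C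
Reagents that add atoms: none
Why: Fluoride unmasks the ring-A phenoxide, whose para carbon C4a adds to the quinone methide carbon C1 (dearomative 1,6-conjugate addition of the Ar1-5 para-alkylation type, 5-exo-trig) to close the cyclopentane C4a–C1–C2–C3–C4 of spiro[4.5]decadienone 21; direct six-membered closure at C8a is not open to a phenoxide because C8a is meta to O−. In the quinone methide, allylic 1,3-strain keeps the small C2–OH rather than the tert-butyl ester in the plane next to the quinoid ring and the C3–C4 tether delivers C4a to one face only, so C1 should form with the aryl cis to C2–OH (the spiro centre itself is lost again). Acid then protonates the dienone and C1 shifts suprafacially, with retention, from C4a to C8a (dienone–phenol rearrangement), which expands the five-membered ring to the six-membered ring and restores ring A as the 7-hydroxy-6-methoxy arene. The selectivity needed is migration of C1, not C4, and to C8a, not C5: C1 is the benzylic carbon that best carries positive charge, and C8a is the unsubstituted enone β-carbon, whereas C5 is the electron-rich β-carbon of the C6 enol ether and is flanked by OMe. If the protonated dienone ionises at C1–C4a instead, the benzylic cation should reclose at C8a to the same product, with the aryl again trans to the ester.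

Step 18
Reactants: 22 tert-butyl plicatate 3-O/CH2O-acetonide 3'-O-MOM ether
Product: 23 plicatic acid, (1S,2S,3R)-1-(3,4-dihydroxy-5-methoxyphenyl)-2,3,7-trihydroxy-3-(hydroxymethyl)-6-methoxy-1,2,3,4-tetrahydronaphthalene-2-carboxylic acid
Conditions: CF3CO2H/H2O (9:1), 0 °C → rt; evaporation, reverse-phase chromatography
Reagents that add atoms: none
Why: Aqueous acidolysis should remove the tert-butyl ester, the acetonide and the MOM acetal in one operation without touching the three stereocentres, none of which is enolisable or readily ionised, and the water present should disfavour closure of the strained trans-fused γ-lactone.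

**Compound list**

1 | methyl 3,4-dihydroxy-5-methoxybenzoate | COC(=O)c1cc(O)c(O)c(OC)c1 | starting material
2 | methyl 4-(benzyloxy)-3-hydroxy-5-methoxybenzoate | COC(=O)c1cc(O)c(OCc2ccccc2)c(OC)c1 | intermediate
3 | methyl 4-(benzyloxy)-3-methoxy-5-(methoxymethoxy)benzoate | COC(=O)c1cc(OCOC)c(OCc2ccccc2)c(OC)c1 | intermediate
4 | tert-butyl acetate | CC(=O)OC(C)(C)C | starting material
5 | tert-butyl 3-[4-(benzyloxy)-3-methoxy-5-(methoxymethoxy)phenyl]-3-oxopropanoate | CC(C)(C)OC(=O)CC(=O)c1cc(OC)c(OCc2ccccc2)c(OCOC)c1 | intermediate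
6 | tert-butyl (3R)-3-[4-(benzyloxy)-3-methoxy-5-(methoxymethoxy)phenyl]-3-hydroxypropanoate | CC(C)(C)OC(=O)C[C@@H](O)c1cc(OC)c(OCc2ccccc2)c(OCOC)c1 | intermediate
7 | ethyl diazoacetate | CCOC(=O)C=[N+]=[N-] | starting material
8 | tert-butyl (3R)-3-[4-(benzyloxy)-3-methoxy-5-(methoxymethoxy)phenyl]-3-(2-ethoxy-2-oxoethoxy)propanoate | CCOC(=O)CO[C@H](CC(=O)OC(C)(C)C)c1cc(OC)c(OCc2ccccc2)c(OCOC)c1 | intermediate
9 | tert-butyl (2R)-2-[4-(benzyloxy)-3-methoxy-5-(methoxymethoxy)phenyl]-4-oxooxolane-3-carboxylate (C3 undefined) | CC(C)(C)OC(=O)C1C(=O)CO[C@H]1c1cc(OC)c(OCc2ccccc2)c(OCOC)c1 | intermediate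
10 | tert-butyl (2S)-2-[4-(benzyloxy)-3-methoxy-5-(methoxymethoxy)phenyl]-4-(trifluoromethanesulfonyloxy)-2,5-dihydrofuran-3-carboxylate | CC(C)(C)OC(=O)C1=C(OS(=O)(=O)C(F)(F)F)CO[C@H]1c1cc(OC)c(OCc2ccccc2)c(OCOC)c1 | intermediate
11 | vanillin | COc1cc(C=O)ccc1O | starting material
12 | 3-methoxy-4-(triisopropylsilyloxy)benzaldehyde | COc1cc(C=O)ccc1O[Si](C(C)C)(C(C)C)C(C)C | intermediate
13 | [3-methoxy-4-(triisopropylsilyloxy)phenyl]methanol | COc1cc(CO)ccc1O[Si](C(C)C)(C(C)C)C(C)C | intermediate
14 | 4-(chloromethyl)-2-methoxy-1-(triisopropylsilyloxy)benzene | COc1cc(CCl)ccc1O[Si](C(C)C)(C(C)C)C(C)C | intermediate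
15 | [3-methoxy-4-(triisopropylsilyloxy)benzyl]zinc chloride | COc1cc(C[Zn]Cl)ccc1O[Si](C(C)C)(C(C)C)C(C)C | intermediate
16 | tert-butyl (2S)-2-[4-(benzyloxy)-3-methoxy-5-(methoxymethoxy)phenyl]-4-{[3-methoxy-4-(triisopropylsilyloxy)phenyl]methyl}-2,5-dihydrofuran-3-carboxylate | COc1cc(CC2=C(C(=O)OC(C)(C)C)[C@H](c3cc(OC)c(OCc4ccccc4)c(OCOC)c3)OC2)ccc1O[Si](C(C)C)(C(C)C)C(C)C | intermediate
17 | tert-butyl (2S,3S,4R)-2-[4-(benzyloxy)-3-methoxy-5-(methoxymethoxy)phenyl]-3,4-dihydroxy-4-{[3-methoxy-4-(triisopropylsilyloxy)phenyl]methyl}oxolane-3-carboxylate | COc1cc(C[C@@]2(O)CO[C@@H](c3cc(OC)c(OCc4ccccc4)c(OCOC)c3)[C@@]2(O)C(=O)OC(C)(C)C)ccc1O[Si](C(C)C)(C(C)C)C(C)C | intermediate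
18 | tert-butyl (2S,3R)-2,3-dihydroxy-3-(hydroxymethyl)-2-{[4-hydroxy-3-methoxy-5-(methoxymethoxy)phenyl]methyl}-4-[3-methoxy-4-(triisopropylsilyloxy)phenyl]butanoate | COc1cc(C[C@@](O)(CO)[C@](O)(C(=O)OC(C)(C)C)Cc2cc(OC)c(O)c(OCOC)c2)ccc1O[Si](C(C)C)(C(C)C)C(C)C | intermediate
19 | tert-butyl (2S)-2-hydroxy-3-[4-hydroxy-3-methoxy-5-(methoxymethoxy)phenyl]-2-[(4R)-4-{[3-methoxy-4-(triisopropylsilyloxy)phenyl]methyl}-2,2-dimethyl-1,3-dioxolan-4-yl]propanoate | COc1cc(C[C@]2(OC(C)(C)OC2)[C@](O)(C(=O)OC(C)(C)C)Cc2cc(OC)c(O)c(OCOC)c2)ccc1O[Si](C(C)C)(C(C)C)C(C)C | intermediate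
20 | p-quinone methide of 19 at C1 (exocyclic C=C geometry undefined) | COc1cc(C[C@]2(OC(C)(C)OC2)[C@](O)(C(=O)OC(C)(C)C)C=C2C=C(OC)C(=O)C(OCOC)=C2)ccc1O[Si](C(C)C)(C(C)C)C(C)C | intermediate
21 | spiro[4.5]deca-6,9-dien-8-one: cyclopentane C4a(spiro)–C1–C2–C3–C4 with 1-aryl (4'-OH, 3'-OMOM, 5'-OMe), 2-OH, 2-CO2t-Bu, 3-spiro-acetonide; dienone ring with OMe next to C=O (spiro centre undefined) | COC1=CC2(C=CC1=O)[C@H](c1cc(OC)c(O)c(OCOC)c1)[C@@](O)(C(=O)OC(C)(C)C)[C@](OC(C)(C)O3)(C3)C2 | intermediate
22 | tert-butyl plicatate 3-O/CH2O-acetonide 3'-O-MOM ether (1S,2S,3R) | COc1cc2c(cc1O)[C@H](c1cc(OC)c(O)c(OCOC)c1)[C@@](O)(C(=O)OC(C)(C)C)[C@](OC(C)(C)O3)(C3)C2 | intermediate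
23 | plicatic acid, (1S,2S,3R)-1-(3,4-dihydroxy-5-methoxyphenyl)-2,3,7-trihydroxy-3-(hydroxymethyl)-6-methoxy-1,2,3,4-tetrahydronaphthalene-2-carboxylic acid | COc1cc2c(cc1O)[C@H](c1cc(O)c(O)c(OC)c1)[C@@](O)(C(=O)O)[C@](O)(CO)C2 | target

**Step count and risks**

Total step count: 18. Longest linear sequence: 14 steps (steps 1–7 and 12–18).

Steps most likely to fail:

1. Step 17 (key step). The quinone methide may be intercepted by fluoride, water or intermolecular O-alkylation before the ipso carbon attacks, or the 1,2-shift may go to the wrong terminus or move the wrong carbon. The fallback sets out from 20 and returns at 22. BF3·OEt2 (1.1 equiv) in CH2Cl2 at −78 °C activates the quinone methide so that C8a of the still silylated ring A (para to OMe) attacks C1 directly in an intramolecular Friedel–Crafts alkylation. This should give the 7-O-triisopropylsilyl ether of 22 F1, with the aryl trans to the ester; TBAF in THF at 0 °C then gives 22.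

2. Step 13. Osmylation of the tetrasubstituted, ester-deactivated alkene may be too slow, so that conversion stalls or the arenes are over-oxidised. The fallback sets out from 16 and returns at 17, with the alkene osmylated one oxidation level lower. DIBAL-H (CH2Cl2, −78 → 0 °C) reduces the ester to the allylic alcohol, (2S)-3-(hydroxymethyl)-2,5-dihydrofuran F2. Its electron-rich alkene should be dihydroxylated readily (OsO4 cat., NMO, acetone/H2O), again anti to the aryl, to the oxolane triol F3. TEMPO/PhI(OAc)2 in MeCN/H2O oxidises the primary alcohol through the hydroxy aldehyde F4 to the hydroxy acid F5. O-tert-Butyl-N,N'-diisopropylisourea (CH2Cl2, rt) re-forms the tert-butyl ester, which is 17.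

3. Step 6. The ester enolate may expel the glycolate alkoxide by β-elimination (retro-oxa-Michael), with loss of material and, on re-addition, erosion of enantiomeric purity. The fallback sets out from 6 and returns at 9. LDA (2.2 equiv) in THF at −78 °C gives the alkoxide–enolate dianion (Fráter–Seebach type), which has no leaving group to eliminate. C-Acylation with 2-chloro-N-methoxy-N-methylacetamide gives the γ-chloro-β-keto ester F6. K2CO3 in acetone at rt then closes the oxolanone by intramolecular O-alkylation (5-exo-tet) to 9.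

Further compounds
F1 | step 17 | 7-O-triisopropylsilyl ether of 22 | COc1cc2c(cc1O[Si](C(C)C)(C(C)C)C(C)C)[C@H](c1cc(OC)c(O)c(OCOC)c1)[C@@](O)(C(=O)OC(C)(C)C)[C@](OC(C)(C)O3)(C3)C2
F2 | step 13 | [(2S)-2-[4-(benzyloxy)-3-methoxy-5-(methoxymethoxy)phenyl]-4-{[3-methoxy-4-(triisopropylsilyloxy)phenyl]methyl}-2,5-dihydrofuran-3-yl]methanol | COc1cc(CC2=C(CO)[C@H](c3cc(OC)c(OCc4ccccc4)c(OCOC)c3)OC2)ccc1O[Si](C(C)C)(C(C)C)C(C)C
F3 | step 13 | oxolane triol, the CH2OH analogue of 17 (same configuration at all three centres) | COc1cc(C[C@@]2(O)CO[C@@H](c3cc(OC)c(OCc4ccccc4)c(OCOC)c3)[C@@]2(O)CO)ccc1O[Si](C(C)C)(C(C)C)C(C)C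
F4 | step 13 | hydroxy aldehyde, the CHO analogue of 17 | COc1cc(C[C@@]2(O)CO[C@@H](c3cc(OC)c(OCc4ccccc4)c(OCOC)c3)[C@@]2(O)C=O)ccc1O[Si](C(C)C)(C(C)C)C(C)C
F5 | step 13 | hydroxy acid, the CO2H analogue of 17 | COc1cc(C[C@@]2(O)CO[C@@H](c3cc(OC)c(OCc4ccccc4)c(OCOC)c3)[C@@]2(O)C(=O)O)ccc1O[Si](C(C)C)(C(C)C)C(C)C
F6 | step 6 | tert-butyl 2-[(R)-[4-(benzyloxy)-3-methoxy-5-(methoxymethoxy)phenyl](hydroxy)methyl]-4-chloro-3-oxobutanoate | CC(C)(C)OC(=O)C(C(=O)CCl)[C@@H](O)c1cc(OC)c(OCc2ccccc2)c(OCOC)c1
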